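**Retrosynthetic overview** (quinolizidine numbering: ring A = N5/C4/C3/C2/C1/C9a, ring B = N5/C6–C9/C9a)
1. The target is a C2-symmetric 16-membered bis(3-methylquinolizidin-2-one), each unit 1R,3R,9S,9aS. C1 and C3 epimerise by enolisation and C9a by retro-aza-Michael/aza-Michael, so only C9 has to be carried through.
2. Key disconnection: both C1–C9a bonds, made by a double transannular Mannich closure of a bis-iminium generated by anodic decarboxylation of a 24-membered bis(N-alkyl pipecolic acid). The carboxyl group marks C9a as the only carbon that can become iminium.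
3. The 24-membered ring comes from two N5–C4 aza-Michael bonds between two copies of one 3-substituted pipecolic acid carrying an isopropenyl ketone: first an intermolecular addition of the free amino acid to its N-Boc tert-butyl ester form, then a ring closure at high dilution.
4. The monomer comes from a cis-3-(hydroxymethyl)pipecolate by chain extension; ring B comes from D-aspartate by β-alkylation and N-cyclisation with 1-chloro-3-iodopropane. The aspartate α-centre sets C9, and its carboxyl is later lost as CO2.
5. Ring order: ring B, then the 24-membered macrocycle, then both rings A (contraction to the 16-membered carbocycle), then equilibration.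

Assumption: for a fixed 9S centre the drawn C1/C3/C9a arrangement (trans-fused, 3-methyl and 9-alkyl equatorial, 1-alkyl axial) is the thermodynamic one; the Boc-D-Asp-OtBu starting material is taken as purchasable.

**Step 1**
Reactants: 1 N-Boc-D-aspartic acid 1-tert-butyl ester
Product: 2 1-tert-butyl 4-methyl N-Boc-D-aspartate
Conditions: MeI, K2CO3, DMF, 0 °C → rt
Reagents that add atoms: iodomethane (CI)
Why: SN2 O-alkylation of the carboxylate differentiates the two carboxyls; the stereocentre is not touched.

**Step 2**
Reactants: 2 1-tert-butyl 4-methyl N-Boc-D-aspartate; 3 1-chloro-3-iodopropane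
Product: 5 1,2-di-tert-butyl 3-methyl (2R,3S)-piperidine-1,2,3-tricarboxylate, via open-chain (2R,3S)-3-(3-chloropropyl)aspartate diester 4 (not isolated)
Conditions: LiN(SiMe3)2 (2.1 equiv), THF, −78 °C; 3, −78 → −30 °C; then DMPU, NaI (0.2 equiv), 45 °C
Reagents that add atoms: none
Why: Dianion (N-lithiocarbamate/ester enolate) β-alkylation of aspartate, a Fráter–Seebach-type 1,2-induction in which the iodide is displaced anti to the NBoc group of the chelated enolate, sets the future C9 centre (3S) from the purchased C2 centre, and 6-exo-tet N-alkylation of the carbamate anion then closes ring B as the cis-2,3-diester.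

**Step 3**
Reactants: 5 1,2-di-tert-butyl 3-methyl (2R,3S)-piperidine-1,2,3-tricarboxylate
Product: 6 di-tert-butyl (2R,3S)-3-(hydroxymethyl)piperidine-1,2-dicarboxylate
Conditions: LiBH4, MeOH (1 equiv), THF, 0 °C; aq NH4Cl quench at 0 °C
Reagents that add atoms: none
Why: Chemoselective borohydride reduction of the methyl ester beside the hindered tert-butyl ester and the carbamate, quenched cold to avoid lactonisation; C3 is no longer α to a carbonyl and is configurationally locked.

**Step 4**
Reactants: 6 di-tert-butyl (2R,3S)-3-(hydroxymethyl)piperidine-1,2-dicarboxylate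
Product: 7 di-tert-butyl (2R,3S)-3-(iodomethyl)piperidine-1,2-dicarboxylate
Conditions: I2, PPh3, imidazole, CH2Cl2, 0 °C → rt
Reagents that add atoms: iodine (II)
Why: Appel-type iodination of a primary alcohol; no stereocentre is involved.

**Step 5**
Reactants: 7 di-tert-butyl (2R,3S)-3-(iodomethyl)piperidine-1,2-dicarboxylate; 8 pent-4-en-1-ylmagnesium bromide
Product: 9 di-tert-butyl (2R,3S)-3-(hex-5-en-1-yl)piperidine-1,2-dicarboxylate
Conditions: 8 (1.5 equiv), Li2CuCl4 (5 mol %), THF, −20 → 0 °C
Reagents that add atoms: none
Why: Kochi-type copper-catalysed sp3–sp3 cross-coupling of a primary iodide with a Grignard reagent, which at low temperature outruns addition to the tert-butyl ester and carbamate.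

**Step 6**
Reactants: 9 di-tert-butyl (2R,3S)-3-(hex-5-en-1-yl)piperidine-1,2-dicarboxylate; 10 2-bromopropene
Product: 12 di-tert-butyl (2R,3S)-3-(8-methyl-7-oxonon-8-en-1-yl)piperidine-1,2-dicarboxylate, via B-alkyl-9-BBN hydroboration adduct 11 (not isolated)
Conditions: 9-BBN dimer, THF, 0 °C → rt; then 10, CO (5 atm), Pd(PPh3)4 (5 mol %), K3PO4 (3 M aq), dioxane, 60 °C
Reagents that add atoms: carbon monoxide ([C-]#[O+])
Why: Anti-Markovnikov hydroboration followed by carbonylative B-alkyl Suzuki–Miyaura coupling (the acyl-palladium intermediate is intercepted by the alkylborane) builds the isopropenyl ketone in one pot.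

**Step 7**
Reactants: 12 di-tert-butyl (2R,3S)-3-(8-methyl-7-oxonon-8-en-1-yl)piperidine-1,2-dicarboxylate
Product: 13 (2R,3S)-3-(8-methyl-7-oxonon-8-en-1-yl)piperidine-2-carboxylic acid trifluoroacetate salt
Conditions: TFA/CH2Cl2 (1:1), 0 °C → rt; evaporate, triturate with Et2O
Reagents that add atoms: trifluoroacetic acid (OC(=O)C(F)(F)F)
Why: Acidolysis of the Boc group and the tert-butyl ester; keeping the amine as its trifluoroacetate salt blocks self-addition to the enone until base is added.

**Step 8**
Reactants: 13 (2R,3S)-3-(8-methyl-7-oxonon-8-en-1-yl)piperidine-2-carboxylic acid trifluoroacetate salt; 12 di-tert-butyl (2R,3S)-3-(8-methyl-7-oxonon-8-en-1-yl)piperidine-1,2-dicarboxylate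
Product: 14 linear head-to-tail mono-adduct (N-alkylated pipecolic acid joined to an N-Boc tert-butyl ester unit)
Conditions: 12 (3 equiv, 0.5 M), K2CO3 (1.5 equiv), MeOH, 40 °C, 13 added over 6 h; work-up at pH 6; excess 12 recovered by chromatography
Reagents that add atoms: none
Why: Intermolecular aza-Michael addition of the freed secondary amine to the isopropenyl ketone of 12, whose own nitrogen is blocked as the carbamate, so only one N5–C4 bond can form and the excess of 12 outcompetes the enone of 13; the new CH(CH3) centre forms as a mixture that converges in step 11.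

**Step 9**
Reactants: 14 linear head-to-tail mono-adduct (N-alkylated pipecolic acid joined to an N-Boc tert-butyl ester unit)
Product: 16 24-membered head-to-tail bis(N-alkyl pipecolic acid) macrocycle, via seco-diacid bis(trifluoroacetate) 15 (not isolated)
Conditions: TFA/CH2Cl2 (1:1), 0 °C → rt, evaporate; then syringe-pump addition over 24 h to K2CO3, MeOH/H2O (4:1), 45 °C, final 1 mM; adjust to pH 7, desalt on HP-20 resin
Reagents that add atoms: none
Why: Acidolysis of the remaining Boc and tert-butyl ester, then intramolecular aza-Michael ring closure under high dilution to the strain-free 24-membered ring, the reversibility of the addition letting mis-linked oligomers re-enter; the second CH(CH3) centre also forms as a mixture that converges in step 11.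

**Step 10**
Reactants: 16 24-membered head-to-tail bis(N-alkyl pipecolic acid) macrocycle
Product: 19 (9S,9'S) bis-quinolizidin-2-one macrocycle as epimer mixture at C1/C3/C9a, via bis(2-methoxypiperidine) 17 (not isolated), via bis-iminium bis(trifluoroacetate) 18 (not isolated)
Conditions: graphite anode, Pt cathode, undivided cell, NaOMe (0.2 equiv), MeOH, 0 °C, 10 mA cm−2, 2.5 F mol−1 per CO2H; then evaporate (<10 °C), CH2Cl2, TFA (10 equiv), −20 → 25 °C, same vessel; NaHCO3 work-up
Reagents that add atoms: none
Why: Proposed new method: anodic two-electron oxidation of each amino-carboxylate expels CO2 far faster than any α-C–H is lost, so the iminium precursor arises only at the carbon that carried the carboxyl (C9a, never C6 or C4); methanol traps it in the cell as an N,O-acetal, which keeps the adjacent C9–H from enamine exchange, and base-free ionisation with TFA in the same vessel lets the acid-formed enol of each ketone close ring A by transannular Mannich reaction, contracting the 24-membered ring to the 16-membered carbocycle, with C9a formed under the influence of the neighbouring C9 centre; the closest known chemistry is non-Kolbe (Hofer–Moest) electrolysis of α-amino acids to N,O-acetals and iminium ions and the decarbonylative iminium–Mannich cyclisation of tertiary α-amino acids, neither of which has been shown as a double transannular closure of a macrocyclic bis(amino acid).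

**Step 11**
Reactants: 19 (9S,9'S) bis-quinolizidin-2-one macrocycle as epimer mixture at C1/C3/C9a
Product: 20 target CNP0268544.9 (each quinolizidinone unit 1R,3R,9S,9aS)
Conditions: K2CO3 (0.5 equiv), MeOH, 50 °C, 24 h
Reagents that add atoms: none
Why: Thermodynamic equilibration: enolisation epimerises C1 and C3, and reversible retro-aza-Michael/aza-Michael across N5–C9a (a β-amino ketone) epimerises C9a, while C9 is untouched, so the mixture converges on the most stable isomer (trans-fused, 3-methyl and 9-alkyl equatorial, 1-alkyl axial to avoid the peri clash with the C9 chain).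

**Compound list**
1 | N-Boc-D-aspartic acid 1-tert-butyl ester | CC(C)(C)OC(=O)N[C@H](CC(=O)O)C(=O)OC(C)(C)C | starting material
2 | 1-tert-butyl 4-methyl N-Boc-D-aspartate | CC(C)(C)OC(=O)N[C@H](CC(=O)OC)C(=O)OC(C)(C)C | intermediate
3 | 1-chloro-3-iodopropane | ClCCCI | starting material
4 | 1-tert-butyl 4-methyl (2R,3S)-N-Boc-3-(3-chloropropyl)aspartate | CC(C)(C)OC(=O)N[C@H]([C@H](CCCCl)C(=O)OC)C(=O)OC(C)(C)C | intermediate
5 | 1,2-di-tert-butyl 3-methyl (2R,3S)-piperidine-1,2,3-tricarboxylate (cis) | CC(C)(C)OC(=O)N1[C@@H](C(=O)OC(C)(C)C)[C@@H](C(=O)OC)CCC1 | intermediate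
6 | di-tert-butyl (2R,3S)-3-(hydroxymethyl)piperidine-1,2-dicarboxylate | CC(C)(C)OC(=O)N1[C@@H](C(=O)OC(C)(C)C)[C@@H](CO)CCC1 | intermediate
7 | di-tert-butyl (2R,3S)-3-(iodomethyl)piperidine-1,2-dicarboxylate | CC(C)(C)OC(=O)N1[C@@H](C(=O)OC(C)(C)C)[C@@H](CI)CCC1 | intermediate
8 | pent-4-en-1-ylmagnesium bromide | C=CCCC[Mg]Br | starting material
9 | di-tert-butyl (2R,3S)-3-(hex-5-en-1-yl)piperidine-1,2-dicarboxylate | CC(C)(C)OC(=O)N1[C@@H](C(=O)OC(C)(C)C)[C@@H](CCCCC=C)CCC1 | intermediate
10 | 2-bromopropene | CC(Br)=C | starting material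
11 | 9-[6-((2R,3S)-1,2-bis(tert-butoxycarbonyl)piperidin-3-yl)hexyl]-9-borabicyclo[3.3.1]nonane | CC(C)(C)OC(=O)N1[C@@H](C(=O)OC(C)(C)C)[C@@H](CCCCCCB2C3CCCC2CCC3)CCC1 | intermediate
12 | di-tert-butyl (2R,3S)-3-(8-methyl-7-oxonon-8-en-1-yl)piperidine-1,2-dicarboxylate | CC(C)(C)OC(=O)N1[C@@H](C(=O)OC(C)(C)C)[C@@H](CCCCCCC(=O)C(C)=C)CCC1 | intermediate
13 | (2R,3S)-3-(8-methyl-7-oxonon-8-en-1-yl)piperidine-2-carboxylic acid trifluoroacetate salt | OC(=O)[C@@H]1NCCC[C@@H]1CCCCCCC(=O)C(C)=C.OC(=O)C(F)(F)F | intermediate
14 | linear mono-adduct: (2R,3S)-pipecolic acid whose N carries the CH2–CH(CH3)–C(=O)–(CH2)6 chain of a (2R,3S)-N-Boc tert-butyl ester unit, and which keeps its own 8-methyl-7-oxonon-8-enyl chain (CH(CH3) centre undefined) | CC(C)(C)OC(=O)N1[C@@H](C(=O)OC(C)(C)C)[C@@H](CCCCCCC(=O)C(C)CN2CCC[C@H](CCCCCCC(=O)C(C)=C)[C@@H]2C(=O)O)CCC1 | intermediate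
15 | seco-diacid: 14 without Boc and tert-butyl ester, as bis(trifluoroacetate) salt | OC(=O)[C@@H]1NCCC[C@@H]1CCCCCCC(=O)C(C)CN2CCC[C@H](CCCCCCC(=O)C(C)=C)[C@@H]2C(=O)O.OC(=O)C(F)(F)F.OC(=O)C(F)(F)F | intermediate
16 | 24-membered macrocycle of two (2R,3S)-pipecolic acid units, each N bonded to CH2–CH(CH3)–C(=O)–(CH2)6– ending on C3 of the other unit (CH(CH3) centres undefined) | OC(=O)[C@@H]1N2CC(C)C(=O)CCCCCC[C@H]3CCCN(CC(C)C(=O)CCCCCC[C@H]1CCC2)[C@H]3C(=O)O | intermediate
17 | the same macrocycle with OCH3 in place of each CO2H (bis N,O-acetal, C2 centres undefined) | COC1N2CC(C)C(=O)CCCCCC[C@H]3CCCN(CC(C)C(=O)CCCCCC[C@H]1CCC2)C3OC | intermediate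
18 | macrocyclic bis(2,3,4,5-tetrahydropyridinium) dication, bis(trifluoroacetate) | C1=[N+]2CC(C)C(=O)CCCCCC[C@H]3CCC[N+](CC(C)C(=O)CCCCCC[C@H]1CCC2)=C3.[O-]C(=O)C(F)(F)F.[O-]C(=O)C(F)(F)F | intermediate
19 | 16-membered bis(3-methylquinolizidin-2-one), 9S and 9'S fixed, C1/C3/C9a as epimer mixture | CC1CN2CCC[C@@H]3CCCCCC4C(=O)C(C)CN5CCC[C@H](CCCCCC(C1=O)C32)C45 | intermediate
20 | target: C2-symmetric 16-membered bis(3-methylquinolizidin-2-one) linked C1–(CH2)5–C9' and C1'–(CH2)5–C9, each unit 1R,3R,9S,9aS | C[C@@H]1CN2CCC[C@@H]3CCCCC[C@H]4C(=O)[C@H](C)CN5CCC[C@H](CCCCC[C@@H](C1=O)[C@H]32)[C@@H]45 | target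

**Totals**
Total steps: 11. Longest linear sequence: 11 (fully linear from 1; 12 is used both as the precursor of 13 and as its partner in step 8).

**Three steps most likely to fail, with fallbacks**

Step 10 (the proposed new electrochemical step). Risks are incomplete double decarboxylation and partial epimerisation at C9 through iminium–enamine exchange. Because the product is a dimer of two enantiopure halves, a single epimerisation gives a separable diastereomer; the enantiomer forms only if both C9 centres invert. The fallback uses known chemistry and sets out from 16: oxalyl chloride (CH2Cl2, 0 °C) gives the bis(acyl chloride) dihydrochloride F4, which on warming to 40 °C loses CO (the established decarbonylation of tertiary α-amino acid chlorides) to give the macrocyclic bis-iminium dichloride F5, the same dication as in 18. This cyclises under the HCl present, or after addition of TFA, and after NaHCO3 work-up the route is rejoined at 19.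

Step 9 (closure of the 24-membered ring). Risks are oligomerisation and slow addition of the hindered pipecolate nitrogen to the α-methyl enone at 1 mM. The fallback sets out from 13 and replaces the directed assembly through 14 and 15 by dynamic self-assembly. 13 is stirred with K2CO3 in MeOH/H2O (4:1) at 5 mM and 45 °C for 72 h, so that reversible aza-Michael addition builds head-to-tail oligomers and funnels them under thermodynamic control into the cyclodimer. The cyclodimer is the smallest strain-free ring, since closure of the monomer would need a bridged 12-membered ring. This fallback makes no compound outside the list (none F0) and rejoins the route at 16.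

Step 2 (β-alkylation and ring closure). Risks are a low yield with the unactivated iodide and modest anti selectivity; the syn isomer would carry the wrong C9 configuration and has to be removed. The fallback sets out from 2: the dianion is allylated instead (LiN(SiMe3)2, allyl bromide, −78 °C) to give 1-tert-butyl 4-methyl (2R,3S)-3-allyl-N-Boc-aspartate F1. Hydroboration–oxidation (9-BBN; NaBO3·4H2O) gives the 3-(3-hydroxypropyl)aspartate F2, mesylation (MsCl, Et3N) gives the mesylate F3, and LiN(SiMe3)2 (1.05 equiv) in THF/DMPU at 0 °C → rt closes the ring through the carbamate anion without epimerising C3, rejoining the route at 5.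

**Further compounds**
F1 | step 2 | 1-tert-butyl 4-methyl (2R,3S)-3-allyl-N-Boc-aspartate | CC(C)(C)OC(=O)N[C@H]([C@H](CC=C)C(=O)OC)C(=O)OC(C)(C)C
F2 | step 2 | 1-tert-butyl 4-methyl (2R,3S)-N-Boc-3-(3-hydroxypropyl)aspartate | CC(C)(C)OC(=O)N[C@H]([C@H](CCCO)C(=O)OC)C(=O)OC(C)(C)C
F3 | step 2 | 1-tert-butyl 4-methyl (2R,3S)-N-Boc-3-[3-(methylsulfonyloxy)propyl]aspartate | CC(C)(C)OC(=O)N[C@H]([C@H](CCCOS(C)(=O)=O)C(=O)OC)C(=O)OC(C)(C)C
F0 | step 9 | none | none
F4 | step 10 | bis(acyl chloride) of 16, dihydrochloride | ClC(=O)[C@@H]1N2CC(C)C(=O)CCCCCC[C@H]3CCCN(CC(C)C(=O)CCCCCC[C@H]1CCC2)[C@H]3C(Cl)=O.Cl.Cl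
F5 | step 10 | macrocyclic bis(2,3,4,5-tetrahydropyridinium) dichloride | C1=[N+]2CC(C)C(=O)CCCCCC[C@H]3CCC[N+](CC(C)C(=O)CCCCCC[C@H]1CCC2)=C3.[Cl-].[Cl-]
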